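**Retrosynthetic overview**
1. Numbering used throughout (eudesmane type): ring A = C1, C2, C3, C4, C5, C10; ring B = C5 to C10; C1 carries the benzylic carbon C1', C4 the carbinol, C7 the 2-propenyl group (C11 to C13), C10 the angular methyl; β is the face of that methyl.
2. End game: the 3-methylbutanoyl and formyl groups come from two directed ortho-lithiations of a tris-MOM arylmethyl decalin; the C4 carbinol comes from equatorial methyl addition to a C4 ketone.
3. Key disconnection: C7–C8 (closes ring B) together with C1'–aryl. Enabling feature: C7 of ring B carries the 2-propenyl group, so C7/C11/C12 are a 2-methylallyl unit with C7 as γ-carbon and the C7–C8 bond is the SN2' bond of a C12 phosphate; C8 and C1' are the anti-Markovnikov termini of a vinyl group on C10 and a methylidene group on C1 of ring A.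
4. The monocyclic triene phosphate comes from (R)-4-silyloxy-2-methylcyclohexenone by anti conjugate allylation/C-formylation (sets C5 and C10), cross-metathesis and double Wittig methylenation.
5. Ring order: ring A is bought as the cyclohexenone, the aromatic ring comes from phloroglucinol, ring B is formed last, in the key step.

Key step: step 9

Assumption (chemistry): (R)-4-[(tert-butyldimethylsilyl)oxy]cyclohex-2-en-1-one (1) is taken as a purchasable enantiopure building block.

**Route**

Step 1
Reactants: 1 (R)-4-[(tert-butyldimethylsilyl)oxy]cyclohex-2-en-1-one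
Product: 2 (R)-4-[(tert-butyldimethylsilyl)oxy]-2-iodocyclohex-2-en-1-one
Conditions: I2, pyridine, CH2Cl2, 0 °C to rt
Reagents that add atoms: iodine, II
Why: α-Iodination of the enone through pyridine conjugate addition, iodination and elimination (Baylis–Hillman-type sequence) should give the 2-iodoenone without touching the C4 stereocentre.

Step 2
Reactants: 2 (R)-4-[(tert-butyldimethylsilyl)oxy]-2-iodocyclohex-2-en-1-one
Product: 3 (R)-4-[(tert-butyldimethylsilyl)oxy]-2-methylcyclohex-2-en-1-one
Conditions: trimethylboroxine, Pd(dppf)Cl2 (5 mol%), Cs2CO3, 1,4-dioxane/H2O, 80 °C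
Reagents that add atoms: trimethylboroxine, CB1OB(C)OB(C)O1
Why: Suzuki–Miyaura methylation of the vinyl iodide should install the future angular methyl group on C10 and leaves the silyl ether and the stereocentre untouched.

Step 3
Reactants: 3 (R)-4-[(tert-butyldimethylsilyl)oxy]-2-methylcyclohex-2-en-1-one
Product: 5 (1S,2R,3R)-3-[(tert-butyldimethylsilyl)oxy]-1-methyl-6-oxo-2-(prop-2-enyl)cyclohexane-1-carbaldehyde, via trimethylsilyl enol ether 4 (not isolated)
Conditions: allylMgBr, CuBr·SMe2, LiCl, Me3SiCl, THF, −78 °C; then MeLi, THF, 0 °C; then HCO2CH2CF3, −78 °C; NH4Cl (aq)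
Reagents that add atoms: allylmagnesium bromide, C=CC[Mg]Br; 2,2,2-trifluoroethyl formate, O=COCC(F)(F)F
Why: Allylcopper conjugate addition should occur anti to the C4 silyloxy group (sets C5), and the regiodefined lithium enolate released from 4 should be C-formylated (crossed Claisen acylation) anti to the new allyl group, which sets the quaternary C10 with the methyl cis and the formyl trans to the allyl group.

Step 4
Reactants: 5 (1S,2R,3R)-3-[(tert-butyldimethylsilyl)oxy]-1-methyl-6-oxo-2-(prop-2-enyl)cyclohexane-1-carbaldehyde; 6 2-methylprop-2-en-1-ol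
Product: 7 (1S,2R,3R)-3-[(tert-butyldimethylsilyl)oxy]-2-[(2E)-4-hydroxy-3-methylbut-2-enyl]-1-methyl-6-oxocyclohexane-1-carbaldehyde
Conditions: second-generation Hoveyda–Grubbs catalyst (5 mol%), 6 (5 equiv), CH2Cl2, 40 °C
Reagents that add atoms: none
Why: Olefin cross-metathesis between the monosubstituted allyl group and the 1,1-disubstituted alkene 6 should give the trisubstituted allylic alcohol, mainly as the E isomer (both isomers converge in step 9), while the aldehyde, ketone and silyl ether are inert.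

Step 5
Reactants: 7 (1S,2R,3R)-3-[(tert-butyldimethylsilyl)oxy]-2-[(2E)-4-hydroxy-3-methylbut-2-enyl]-1-methyl-6-oxocyclohexane-1-carbaldehyde
Product: 8 (2E)-4-{(1R,2R,6R)-6-[(tert-butyldimethylsilyl)oxy]-2-ethenyl-2-methyl-3-methylidenecyclohexyl}-2-methylbut-2-en-1-ol
Conditions: Ph3PCH3Br, KN(SiMe3)2 (excess), THF, −78 °C to 60 °C
Reagents that add atoms: methylenetriphenylphosphorane (made in the flask from methyltriphenylphosphonium bromide), C=P(c1ccccc1)(c1ccccc1)c1ccccc1
Why: Double Wittig methylenation should turn the formyl group into the C10 vinyl group (C9=C8) and the hindered C1 ketone into the methylidene group; no stereocentre is formed and none can epimerise because C10 is quaternary.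

Step 6
Reactants: 8 (2E)-4-{(1R,2R,6R)-6-[(tert-butyldimethylsilyl)oxy]-2-ethenyl-2-methyl-3-methylidenecyclohexyl}-2-methylbut-2-en-1-ol
Product: 9 diethyl (2E)-4-{(1R,2R,6R)-6-[(tert-butyldimethylsilyl)oxy]-2-ethenyl-2-methyl-3-methylidenecyclohexyl}-2-methylbut-2-enyl phosphate
Conditions: ClP(O)(OEt)2, pyridine, DMAP (cat.), CH2Cl2, 0 °C
Reagents that add atoms: diethyl chlorophosphate, CCOP(=O)(Cl)OCC
Why: O-Phosphorylation of the primary allylic alcohol (nucleophilic catalysis by DMAP) should give the allylic phosphate leaving group without allylic transposition.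

Step 7
Reactants: 10 phloroglucinol (benzene-1,3,5-triol)
Product: 11 1,3,5-tris(methoxymethoxy)benzene
Conditions: MeOCH2Cl, i-Pr2NEt, CH2Cl2, 0 °C to rt
Reagents that add atoms: chloromethyl methyl ether, COCCl
Why: Williamson-type O-alkylation of the three phenols should give the tris-MOM ether, whose acetal oxygens later direct the ortho-lithiations.

Step 8
Reactants: 11 1,3,5-tris(methoxymethoxy)benzene
Product: 12 2-bromo-1,3,5-tris(methoxymethoxy)benzene
Conditions: NBS (1.0 equiv), CH2Cl2, −20 °C
Reagents that add atoms: N-bromosuccinimide, O=C1CCC(=O)N1Br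
Why: Electrophilic aromatic bromination of the very electron-rich, threefold symmetric arene with one equivalent of NBS should stop at the monobromide.

Step 9
Reactants: 9 diethyl (2E)-4-{(1R,2R,6R)-6-[(tert-butyldimethylsilyl)oxy]-2-ethenyl-2-methyl-3-methylidenecyclohexyl}-2-methylbut-2-enyl phosphate; 12 2-bromo-1,3,5-tris(methoxymethoxy)benzene
Product: 15 4α-[(tert-butyldimethylsilyl)oxy]-10β-methyl-7β-(prop-1-en-2-yl)-1β-[2,4,6-tris(methoxymethoxy)benzyl]-5α-H-trans-decalin, via bis(alkylborane) 13 (not isolated), via cyclised alkylborane 14 (not isolated)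
Conditions: 9-BBN (2.0 equiv), THF, 0 to 40 °C; then CuOAc (10 mol%), KOtBu (1.1 equiv), THF (0.02 M), 50 °C; then 12, Pd(OAc)2 (5 mol%), SPhos (10 mol%), K3PO4 (aq), 65 °C
Reagents that add atoms: none
Why: Proposed new method: 9-BBN should hydroborate only the vinyl and methylidene groups (anti-Markovnikov; the trisubstituted allylic phosphate is too hindered), the methylidene from the α-face because the axial C10 methyl blocks the β-face, which sets C1 (13); the C8 alkylborate then transmetalates to monovalent copper, and the alkylcopper adds across C7=C11 in a 6-exo-trig carbocupration followed by anti β-elimination of phosphate (net intramolecular SN2'), which forms C7–C8, closes ring B and unmasks the 2-propenyl group (14). The closest known reactions are the intermolecular copper-catalysed γ-selective allyl–alkyl coupling of B-alkyl-9-BBN reagents with allylic phosphates and the B-alkyl Suzuki–Miyaura coupling; the ring-closing version on a bis(alkylborane) and the telescoping are new. Ring B closes through a chair-like transition state whose two arms are the trans-diequatorial C5 and C10 substituents of ring A, so the ring fusion is trans and the C11 unit sits equatorial, which sets C7 (β-2-propenyl) for both alkene isomers of 9. γ- over α-attack is secured by ring size (six- against eight-membered) and by the copper mechanism; the C1' borane cannot compete inside the molecule because its attack on C7 would need a bridged bicyclo[3.3.1] transition state with both arms axial, and high dilution suppresses coupling between molecules. The remaining C1' borane is then cross-coupled with 12 by zerovalent palladium/SPhos only after the allylic phosphate is consumed, so π-allylpalladium chemistry cannot interfere.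

Step 10
Reactants: 15 4α-[(tert-butyldimethylsilyl)oxy]-10β-methyl-7β-(prop-1-en-2-yl)-1β-[2,4,6-tris(methoxymethoxy)benzyl]-5α-H-trans-decalin
Product: 16 10β-methyl-7β-(prop-1-en-2-yl)-1β-[2,4,6-tris(methoxymethoxy)benzyl]-5α-H-trans-decalin-4α-ol
Conditions: Bu4NF, THF, 40 °C
Reagents that add atoms: none
Why: Fluoride-mediated desilylation should free the C4 alcohol while the MOM ethers and both alkenes are inert.

Step 11
Reactants: 16 10β-methyl-7β-(prop-1-en-2-yl)-1β-[2,4,6-tris(methoxymethoxy)benzyl]-5α-H-trans-decalin-4α-ol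
Product: 17 10β-methyl-7β-(prop-1-en-2-yl)-1β-[2,4,6-tris(methoxymethoxy)benzyl]-5α-H-trans-decalin-4-one
Conditions: Dess–Martin periodinane, NaHCO3, CH2Cl2, 0 °C to rt
Reagents that add atoms: none
Why: Dess–Martin oxidation should give the C4 ketone under buffered, non-enolising conditions, so the trans ring fusion at C5 is kept.

Step 12
Reactants: 17 10β-methyl-7β-(prop-1-en-2-yl)-1β-[2,4,6-tris(methoxymethoxy)benzyl]-5α-H-trans-decalin-4-one
Product: 18 4α,10β-dimethyl-7β-(prop-1-en-2-yl)-1β-[2,4,6-tris(methoxymethoxy)benzyl]-5α-H-trans-decalin-4β-ol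
Conditions: MeMgBr, CeCl3, THF, −78 to 0 °C
Reagents that add atoms: methylmagnesium bromide, C[Mg]Br
Why: Carbonyl 1,2-addition of the organocerium reagent should occur from the equatorial α-face because axial attack is blocked by the 1,3-diaxial C10 methyl, giving the axial β-alcohol (sets C4), and cerium suppresses enolisation at C5.

Step 13
Reactants: 18 4α,10β-dimethyl-7β-(prop-1-en-2-yl)-1β-[2,4,6-tris(methoxymethoxy)benzyl]-5α-H-trans-decalin-4β-ol
Product: 19 3-{[4β-hydroxy-4α,10β-dimethyl-7β-(prop-1-en-2-yl)-5α-H-trans-decalin-1β-yl]methyl}-2,4,6-tris(methoxymethoxy)benzaldehyde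
Conditions: n-BuLi (2.5 equiv), TMEDA, THF, 0 °C; then DMF, −78 °C to rt; NH4Cl (aq)
Reagents that add atoms: N,N-dimethylformamide, CN(C)C=O
Why: Directed ortho-lithiation between two MOM ethers (the two free ring positions are equivalent) followed by formylation with DMF should give the monoaldehyde; the tertiary alcohol is only deprotonated.

Step 14
Reactants: 19 3-{[4β-hydroxy-4α,10β-dimethyl-7β-(prop-1-en-2-yl)-5α-H-trans-decalin-1β-yl]methyl}-2,4,6-tris(methoxymethoxy)benzaldehyde
Product: 21 3-{[4β-hydroxy-4α,10β-dimethyl-7β-(prop-1-en-2-yl)-5α-H-trans-decalin-1β-yl]methyl}-2,4,6-tris(methoxymethoxy)-5-(3-methylbutanoyl)benzaldehyde, via lithium amino alkoxide 20 (not isolated)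
Conditions: LiN(Me)CH2CH2NMe2 (1.2 equiv), THF, −20 °C; n-BuLi (3 equiv), −20 to 0 °C; i-BuC(O)N(OMe)Me, −78 °C to rt; NH4Cl (aq)
Reagents that add atoms: N-methoxy-N-methyl-3-methylbutanamide, CC(C)CC(=O)N(C)OC
Why: Addition of the lithium amide to the aldehyde gives the α-amino alkoxide 20, which protects the aldehyde in the flask, so the last ring position can be lithiated (directed ortho-metalation) and acylated with the Weinreb amide, whose tetrahedral adduct prevents over-addition; work-up frees both carbonyl groups.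

Step 15
Reactants: 21 3-{[4β-hydroxy-4α,10β-dimethyl-7β-(prop-1-en-2-yl)-5α-H-trans-decalin-1β-yl]methyl}-2,4,6-tris(methoxymethoxy)-5-(3-methylbutanoyl)benzaldehyde
Product: 22 2,4,6-trihydroxy-3-{[4β-hydroxy-4α,10β-dimethyl-7β-(prop-1-en-2-yl)-5α-H-trans-decalin-1β-yl]methyl}-5-(3-methylbutanoyl)benzaldehyde (CNP0561337.2)
Conditions: HCl (2 M in MeOH), THF, rt
Reagents that add atoms: none
Why: Acid-catalysed acetal exchange with methanol should remove the three MOM ethers, each activated by an ortho carbonyl group, under conditions mild enough for the tertiary alcohol and the 2-propenyl group.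

**Compound list**
1 | (R)-4-[(tert-butyldimethylsilyl)oxy]cyclohex-2-en-1-one | O=C1C=C[C@H](O[Si](C)(C)C(C)(C)C)CC1 | starting material
2 | (R)-4-[(tert-butyldimethylsilyl)oxy]-2-iodocyclohex-2-en-1-one | O=C1C(I)=C[C@H](O[Si](C)(C)C(C)(C)C)CC1 | intermediate
3 | (R)-4-[(tert-butyldimethylsilyl)oxy]-2-methylcyclohex-2-en-1-one | O=C1C(C)=C[C@H](O[Si](C)(C)C(C)(C)C)CC1 | intermediate
4 | tert-butyl-dimethyl-{[(1R,2R)-3-methyl-2-(prop-2-enyl)-4-(trimethylsilyloxy)cyclohex-3-en-1-yl]oxy}silane (allyl trans to the silyloxy group) | C=CC[C@@H]1C(C)=C(O[Si](C)(C)C)CC[C@H]1O[Si](C)(C)C(C)(C)C | intermediate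
5 | (1S,2R,3R)-3-[(tert-butyldimethylsilyl)oxy]-1-methyl-6-oxo-2-(prop-2-enyl)cyclohexane-1-carbaldehyde (formyl trans to allyl, allyl trans to silyloxy) | O=C1CC[C@@H](O[Si](C)(C)C(C)(C)C)[C@H](CC=C)[C@@]1(C)C=O | intermediate
6 | 2-methylprop-2-en-1-ol | C=C(C)CO | starting material
7 | (1S,2R,3R)-3-[(tert-butyldimethylsilyl)oxy]-2-[(2E)-4-hydroxy-3-methylbut-2-enyl]-1-methyl-6-oxocyclohexane-1-carbaldehyde | O=C1CC[C@@H](O[Si](C)(C)C(C)(C)C)[C@H](C/C=C(\C)CO)[C@@]1(C)C=O | intermediate
8 | (2E)-4-{(1R,2R,6R)-6-[(tert-butyldimethylsilyl)oxy]-2-ethenyl-2-methyl-3-methylidenecyclohexyl}-2-methylbut-2-en-1-ol | C=C1CC[C@@H](O[Si](C)(C)C(C)(C)C)[C@H](C/C=C(\C)CO)[C@@]1(C)C=C | intermediate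
9 | diethyl (2E)-4-{(1R,2R,6R)-6-[(tert-butyldimethylsilyl)oxy]-2-ethenyl-2-methyl-3-methylidenecyclohexyl}-2-methylbut-2-enyl phosphate | C=C1CC[C@@H](O[Si](C)(C)C(C)(C)C)[C@H](C/C=C(\C)COP(=O)(OCC)OCC)[C@@]1(C)C=C | intermediate
10 | phloroglucinol (benzene-1,3,5-triol) | Oc1cc(O)cc(O)c1 | starting material
11 | 1,3,5-tris(methoxymethoxy)benzene | COCOc1cc(OCOC)cc(OCOC)c1 | intermediate
12 | 2-bromo-1,3,5-tris(methoxymethoxy)benzene | COCOc1cc(OCOC)c(Br)c(OCOC)c1 | intermediate
13 | bis(alkylborane): 9 with a 9-BBN unit on C8 (from the vinyl group) and on C1' (from the methylidene group; C1–H α, CH2B β) | C1CC2CCCC(C1)B2C[C@@H]3CC[C@@H](O[Si](C)(C)C(C)(C)C)[C@H](C/C=C(\C)COP(=O)(OCC)OCC)[C@@]3(C)CCB4C5CCCC4CCC5 | intermediate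
14 | cyclised alkylborane: 4α-[(tert-butyldimethylsilyl)oxy]-10β-methyl-7β-(prop-1-en-2-yl)-5α-H-trans-decalin with a (9-BBN)methyl group at C1β | C=C(C)[C@@H]1CC[C@@]2(C)[C@H](CB3C4CCCC3CCC4)CC[C@@H](O[Si](C)(C)C(C)(C)C)[C@@H]2C1 | intermediate
15 | 4α-[(tert-butyldimethylsilyl)oxy]-10β-methyl-7β-(prop-1-en-2-yl)-1β-[2,4,6-tris(methoxymethoxy)benzyl]-5α-H-trans-decalin | C=C(C)[C@@H]1CC[C@@]2(C)[C@H](Cc3c(OCOC)cc(OCOC)cc3OCOC)CC[C@@H](O[Si](C)(C)C(C)(C)C)[C@@H]2C1 | intermediate
16 | 10β-methyl-7β-(prop-1-en-2-yl)-1β-[2,4,6-tris(methoxymethoxy)benzyl]-5α-H-trans-decalin-4α-ol | C=C(C)[C@@H]1CC[C@@]2(C)[C@H](Cc3c(OCOC)cc(OCOC)cc3OCOC)CC[C@@H](O)[C@@H]2C1 | intermediate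
17 | 10β-methyl-7β-(prop-1-en-2-yl)-1β-[2,4,6-tris(methoxymethoxy)benzyl]-5α-H-trans-decalin-4-one | C=C(C)[C@@H]1CC[C@@]2(C)[C@H](Cc3c(OCOC)cc(OCOC)cc3OCOC)CCC(=O)[C@@H]2C1 | intermediate
18 | 4α,10β-dimethyl-7β-(prop-1-en-2-yl)-1β-[2,4,6-tris(methoxymethoxy)benzyl]-5α-H-trans-decalin-4β-ol | C=C(C)[C@@H]1CC[C@@]2(C)[C@H](Cc3c(OCOC)cc(OCOC)cc3OCOC)CC[C@](C)(O)[C@@H]2C1 | intermediate
19 | 3-{[4β-hydroxy-4α,10β-dimethyl-7β-(prop-1-en-2-yl)-5α-H-trans-decalin-1β-yl]methyl}-2,4,6-tris(methoxymethoxy)benzaldehyde | C=C(C)[C@@H]1CC[C@@]2(C)[C@H](Cc3c(OCOC)c(C=O)c(OCOC)cc3OCOC)CC[C@](C)(O)[C@@H]2C1 | intermediate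
20 | lithium α-amino alkoxide of 19 (adduct of the aldehyde with lithium [2-(dimethylamino)ethyl](methyl)amide; C4 alkoxide also lithiated; aminal carbon unassigned) | C=C(C)[C@@H]1CC[C@@]2(C)[C@H](Cc3c(OCOC)c(C(O[Li])N(C)CCN(C)C)c(OCOC)cc3OCOC)CC[C@](C)(O[Li])[C@@H]2C1 | intermediate
21 | 3-{[4β-hydroxy-4α,10β-dimethyl-7β-(prop-1-en-2-yl)-5α-H-trans-decalin-1β-yl]methyl}-2,4,6-tris(methoxymethoxy)-5-(3-methylbutanoyl)benzaldehyde | C=C(C)[C@@H]1CC[C@@]2(C)[C@H](Cc3c(OCOC)c(C=O)c(OCOC)c(C(=O)CC(C)C)c3OCOC)CC[C@](C)(O)[C@@H]2C1 | intermediate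
22 | 2,4,6-trihydroxy-3-{[4β-hydroxy-4α,10β-dimethyl-7β-(prop-1-en-2-yl)-5α-H-trans-decalin-1β-yl]methyl}-5-(3-methylbutanoyl)benzaldehyde (CNP0561337.2) | C=C(C)[C@@H]1CC[C@@]2(C)[C@H](Cc3c(O)c(C=O)c(O)c(C(=O)CC(C)C)c3O)CC[C@](C)(O)[C@@H]2C1 | target

**Step count and risks**
Total step count: 15. Longest linear sequence: 13 steps (steps 1 to 6 and 9 to 15).

Steps most likely to fail:

1. Step 9 (Proposed new method). The ring-closing carbocupration may be slow, so that coupling between molecules through the C1' borane, incomplete hydroboration selectivity or loss of the borane before the Suzuki stage could take over. The fallback uses known anionic chemistry, sets out from 3 and comes back to the route at 15. The lithium enolate made from 3 as in step 3 would be trapped with phenyl vinyl sulfone (Michael addition anti to the allyl group) to give the keto sulfone F1. Wittig methylenation (Ph3P=CH2) would give the methylidene sulfone F2, and cross-metathesis with 6 would give the allylic alcohol F3. 9-BBN hydroboration of the methylidene group (the only unhindered alkene left) and B-alkyl Suzuki–Miyaura coupling with 12 (Pd(OAc)2, SPhos, K3PO4) would give the arylmethyl sulfone F4, and ClP(O)(OEt)2/pyridine would give the allylic phosphate F5. Deprotonation α to the sulfone with LiN(i-Pr)2 and Pd(PPh3)4-catalysed intramolecular Tsuji–Trost alkylation would close ring B at the same C7–C8 bond (six- over eight-membered ring) and give the bicyclic sulfone F6. Reductive desulfonylation with Na(Hg)/Na2HPO4 in MeOH would then give 15.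

2. Step 3. O-Formylation of the hindered, fully substituted enolate or retro-Claisen loss of the formyl group during the quench may compete with C-formylation. The fallback sets out from 3 and comes back at 5. Compound 4 would be isolated after the conjugate allylation and treated with HC(OMe)3 and BF3·OEt2 in CH2Cl2 at −78 °C (Mukaiyama-type addition to the dimethoxycarbenium ion, anti to the allyl group) to give the keto acetal F7. LiBF4 in wet MeCN would then unmask the aldehyde and give 5.

3. Step 4. Cross-metathesis at the 1,1-disubstituted partner may be slow, with self-metathesis of the allyl group and poor control of alkene geometry. The fallback sets out from 5 and comes back at 7. Cross-metathesis of 5 with 2-methylbut-2-ene (second-generation Grubbs catalyst) would give the prenyl compound F8. Allylic oxidation with catalytic SeO2 and t-BuOOH, which is selective for the (E)-methyl group of a trisubstituted alkene, would then give 7 as the E isomer.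

Further compounds
F1 | step 9 | (2R,3R,4R)-4-[(tert-butyldimethylsilyl)oxy]-2-methyl-2-[2-(phenylsulfonyl)ethyl]-3-(prop-2-enyl)cyclohexan-1-one | O=C1CC[C@@H](O[Si](C)(C)C(C)(C)C)[C@H](CC=C)[C@@]1(C)CCS(=O)(=O)c1ccccc1
F2 | step 9 | methylidene analogue of F1 (C1 ketone replaced by C=CH2) | C=C1CC[C@@H](O[Si](C)(C)C(C)(C)C)[C@H](CC=C)[C@@]1(C)CCS(=O)(=O)c1ccccc1
F3 | step 9 | (2E)-4-{6-[(tert-butyldimethylsilyl)oxy]-2-methyl-3-methylidene-2-[2-(phenylsulfonyl)ethyl]cyclohexyl}-2-methylbut-2-en-1-ol (ring configuration as in 8) | C=C1CC[C@@H](O[Si](C)(C)C(C)(C)C)[C@H](C/C=C(\C)CO)[C@@]1(C)CCS(=O)(=O)c1ccccc1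
F4 | step 9 | arylmethyl sulfone: F3 with the methylidene group replaced by H (α) and a 2,4,6-tris(methoxymethoxy)benzyl group (β) at C1 | COCOc1cc(OCOC)cc(OCOC)c1C[C@@H]1CC[C@@H](O[Si](C)(C)C(C)(C)C)[C@H](C/C=C(\C)CO)[C@@]1(C)CCS(=O)(=O)c1ccccc1
F5 | step 9 | diethyl phosphate of F4 | COCOc1cc(OCOC)cc(OCOC)c1C[C@@H]1CC[C@@H](O[Si](C)(C)C(C)(C)C)[C@H](C/C=C(\C)COP(=O)(OCC)OCC)[C@@]1(C)CCS(=O)(=O)c1ccccc1
F6 | step 9 | 8-(phenylsulfonyl) derivative of 15 (C8 configuration unassigned) | C=C(C)[C@@H]1C(S(=O)(=O)c3ccccc3)C[C@@]2(C)[C@H](Cc3c(OCOC)cc(OCOC)cc3OCOC)CC[C@@H](O[Si](C)(C)C(C)(C)C)[C@@H]2C1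
F7 | step 3 | (2S,3R,4R)-4-[(tert-butyldimethylsilyl)oxy]-2-(dimethoxymethyl)-2-methyl-3-(prop-2-enyl)cyclohexan-1-one | O=C1CC[C@@H](O[Si](C)(C)C(C)(C)C)[C@H](CC=C)[C@@]1(C)C(OC)OC
F8 | step 4 | (1S,2R,3R)-3-[(tert-butyldimethylsilyl)oxy]-1-methyl-2-(3-methylbut-2-enyl)-6-oxocyclohexane-1-carbaldehyde | O=C1CC[C@@H](O[Si](C)(C)C(C)(C)C)[C@H](CC=C(C)C)[C@@]1(C)C=O
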